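**Plan**

Labdane numbering is used throughout: ring A = C1–C5 and C10 (gem-dimethyl on C4), ring B = C5–C10, C17 on C8, C20 on C10, side chain C11–C16 on C9. The target is read as (13E)-6β-acetoxy-7α-(3-methylbutanoyloxy)labda-8,13-dien-15-oic acid (5α-H, 10β-CH3, trans-diaxial diester).
Retrosynthetic cuts, in order: the ester C–O bonds at C6 and C7; C12–C13 and C9–C11 of the side chain; C8–C17; finally C10–C20 together with a temporary C5–C20 bond.
Enabling feature: the C7 oxygen of ring B can be an anisole oxygen. Birch reduction of aromatic ring B leaves one tetrasubstituted alkene, C5=C10, homoallylic to C7–OH. The quaternary C10 with its β-methyl C20 is then a CH2 delivered across C5=C10 from the oxygen face and freed by acid cleavage of C5–C20.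
Forward order: rings A and B come joined in 7-methoxy-1-tetralone (C4 gem-dimethyl added first); Birch reduction, C7 carbinol, cyclopropane, 10-methyl C5=C6 enone; C17, C8=C9 and a C9 vinyl group; C5–H and C6–O through the dissolving-metal enolate; C11–C16 by hydroboration/Suzuki coupling; C8=C9 re-formed; C7 and C6 carbinols adjusted and acylated; acid freed last.
Stereochemistry: C7 (R) from an enzymatic ketone reduction, relayed to C10 by hydroxyl-directed cyclopropanation; C5 by α-face protonation in the enone reduction; the 7α-ester by Mitsunobu inversion of the 7β-alcohol; C6β by α-face hydride addition to the C6 ketone; 13E from an E-enol triflate.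

Key step: step 4

Assumption: an (R)-selective ketoreductase that accepts ketone 4 is found in a commercial enzyme panel, as such enzymes accept 2-tetralones; if not, the fallback for step 3 applies.
Remark: C8 and C9 in compounds 10, 13–18 and 23–25 become trigonal again (steps 8 and 16); the configurations drawn are the expected major ones and are not needed.

Step 1
Reactants: 1 7-methoxy-3,4-dihydronaphthalen-1(2H)-one (7-methoxy-1-tetralone)
Product: 2 7-methoxy-1,1-dimethyl-1,2,3,4-tetrahydronaphthalene
Conditions: TiCl4, Me2Zn, CH2Cl2, −30 °C to rt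
Reagents that add atoms: dimethylzinc, C[Zn]C
Why: Geminal dimethylation of an aryl ketone by Me2TiCl2 made in situ (methyl addition, ionisation of the titanium alkoxide to the tertiary benzylic cation, second methyl transfer) turns C=O into the C4 gem-dimethyl group with the methoxy group fixed at the future C7.

Step 2
Reactants: 2 7-methoxy-1,1-dimethyltetralin
Product: 4 8,8-dimethyl-3,4,5,6,7,8-hexahydronaphthalen-2(1H)-one, via enol ether 3 (not isolated)
Conditions: Li, t-BuOH, NH3(l)/THF, −78 to −33 °C; NH4Cl; then (CO2H)2, MeOH/H2O, rt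
Reagents that add atoms: water, O
Why: Birch reduction protonates the two unsubstituted ring carbons ortho and meta to methoxy (C6 and C9), leaving the enol ether C7=C8 and the tetrasubstituted C5=C10 bond, and oxalic acid hydrolyses only the enol ether so that the alkene stays out of conjugation.

Step 3
Reactants: 4 β,γ-unsaturated C7 ketone
Product: 5 (2R)-8,8-dimethyl-1,2,3,4,5,6,7,8-octahydronaphthalen-2-ol (7β-hydroxy-4,4-dimethyl-5(10)-octalin)
Conditions: (R)-selective ketoreductase, NADP+ (cat.), isopropanol, phosphate buffer pH 7, 30 °C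
Reagents that add atoms: none
Why: Enzymatic (NADPH-dependent ketoreductase) carbonyl reduction with isopropanol as terminal reductant, in which the enzyme pocket tells the C6 flank (next to the alkene and the gem-dimethyl carbon) from the C8 flank and sets C7 as R at neutral pH, where the β,γ-alkene does not migrate.

Step 4
Reactants: 5 homoallylic alcohol
Product: 6 (2R,4aR,8aR)-8,8-dimethyl-1,2,3,4,5,6,7,8-octahydro-4a,8a-methanonaphthalen-2-ol (5β,10β-methano-7β-ol; cyclopropane C5–C20–C10 cis to the hydroxyl)
Conditions: Et2Zn, CH2I2, CH2Cl2, 0 °C to rt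
Reagents that add atoms: diiodomethane, ICI
Why: Et2Zn first gives the C7 zinc alkoxide, which holds the iodomethylzinc carbenoid and transfers CH2 through a concerted butterfly-type transition state to the face of C5=C10 that carries the oxygen, forming C10–C20 and C5–C20 together. The closest known reaction is the hydroxyl-directed Simmons–Smith cyclopropanation (Et2Zn/CH2I2 variant) of cyclohex-3-enols, the reaction type used to bring the angular carbon into 19-nor steroid 5(10)-en-3-ols. The three-membered ring closes by a single syn [2+1] addition of the carbenoid carbon to both alkene carbons, not by a stepwise cyclisation. C5 and C10, the two new stereocentres, are both fixed cis to the C7 oxygen by this intramolecular delivery, so the R carbinol becomes the 10β quaternary centre. Only facial selectivity is required, because C5=C10 is the sole alkene and is electron-rich; it is secured by the pseudo-axial homoallylic zinc alkoxide of the ring B half-chair, which sits over one face while the undirected reaction of this tetrasubstituted alkene is slow.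

Step 5
Reactants: 6 cyclopropyl carbinol
Product: 7 (4aR,8aR)-8,8-dimethyl-3,4,5,6,7,8-hexahydro-4a,8a-methanonaphthalen-2(1H)-one
Conditions: Dess–Martin periodinane, CH2Cl2, rt
Reagents that add atoms: none
Why: Dess–Martin oxidation of the secondary carbinol under near-neutral conditions keeps the acid-labile cyclopropane and provides the C7 ketone needed for ring opening.

Step 6
Reactants: 7 β-cyclopropyl ketone
Product: 8 (4aR)-4a,8,8-trimethyl-4,4a,5,6,7,8-hexahydronaphthalen-2(3H)-one (10β-methyl C5=C6 enone)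
Conditions: conc. HCl, AcOH, 60 °C
Reagents that add atoms: none
Why: Acid-catalysed homo-conjugate cyclopropane opening, in which the enol formed toward C6 pushes electrons into C5 while C20 is protonated; only the C5–C20 bond is aligned with the enol π system, so C20 ends as the methyl on C10 with that centre untouched and C5=C6 in conjugation.

Step 7
Reactants: 8 10-methyl enone
Product: 10 (3S,4aR)-3,4a,8,8-tetramethyl-4,4a,5,6,7,8-hexahydronaphthalen-2(3H)-one (C17 on C8), via lithium dienolate 9 (not isolated)
Conditions: LiN(iPr)2, THF, −78 °C; then MeI, −78 to 0 °C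
Reagents that add atoms: iodomethane, CI
Why: Kinetic α′-deprotonation of the enone (C8 is its only enolisable carbon) and SN2 methylation of the cross-conjugated dienolate install C17; the equatorial 8α-methyl epimer is expected, but the centre is removed in step 8.

Step 8
Reactants: 10 8-methyl enone
Product: 11 (4aR)-3,4a,8,8-tetramethyl-5,6,7,8-tetrahydronaphthalen-2(4aH)-one (C5=C6/C8=C9 dienone)
Conditions: DDQ, 1,4-dioxane, reflux
Reagents that add atoms: none
Why: DDQ dehydrogenation through the C7–C8 dienol with hydride loss from C9, the reaction type that converts steroidal 4-en-3-ones into 1,4-dien-3-ones; the quaternary C4 and C10 leave no other position to oxidise.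

Step 9
Reactants: 11 cross-conjugated dienone
Product: 13 13,14,15,16-tetranorlabda-5,11-dien-7-one (8βH/9βH; vinyl on the α face of C9), via silyl dienol ether 12 (not isolated)
Conditions: CH2=CHMgBr, CuBr·SMe2 (cat.), Me3SiCl, DMPU, THF, −78 °C; then 1 M HCl, 0 °C
Reagents that add atoms: vinylmagnesium bromide, C=C[Mg]Br
Why: Copper-catalysed, Me3SiCl-accelerated conjugate addition of the vinyl Grignard reagent to C9, the only β-carbon bearing hydrogen, from the α face anti to the C10 methyl as in the 1α-alkylation of steroidal 1,4-dien-3-ones; acid hydrolysis of the silyl dienol ether returns the C5=C6 enone.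

Step 10
Reactants: 13 vinyl enone
Product: 15 7-(trimethylsilyloxy)-13,14,15,16-tetranorlabda-6,11-diene (5α-H), via lithium enolate 14 (not isolated)
Conditions: Li (2.2 equiv), t-BuOH (1.0 equiv), NH3(l)/THF, −78 °C; NH3 removed; then Me3SiCl, Et3N, THF, 0 °C
Reagents that add atoms: chlorotrimethylsilane, C[Si](C)(C)Cl
Why: Dissolving-metal (Birch-type) reduction of the enone: C5 is protonated from the α face, away from the C4β and C10 methyls, giving the trans ring fusion, and the regiodefined C6=C7 lithium enolate is trapped on oxygen while the isolated vinyl group is left alone.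

Step 11
Reactants: 15 silyl enol ether
Product: 17 6α-hydroxy-13,14,15,16-tetranorlabd-11-en-7-one, via silyloxy epoxide 16 (not isolated)
Conditions: dimethyldioxirane, acetone/CH2Cl2, −40 °C; then 1 M HCl, THF, 0 °C
Reagents that add atoms: dimethyldioxirane, CC1(C)OO1
Why: Rubottom oxidation: the electron-rich enol ether is epoxidised in preference to the vinyl group, from the α face because the β face of C6 lies under the C4β and C10 methyls, and acid opens the silyloxy epoxide to the 6α-hydroxy ketone (a centre that is reset in steps 20 and 21).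

Step 12
Reactants: 17 α-hydroxy ketone
Product: 18 6α-(tert-butyldimethylsilyloxy)-13,14,15,16-tetranorlabd-11-en-7-one
Conditions: t-BuMe2SiOTf, 2,6-lutidine, CH2Cl2, −78 to 0 °C
Reagents that add atoms: tert-butyldimethylsilyl trifluoromethanesulfonate, CC(C)(C)[Si](C)(C)OS(=O)(=O)C(F)(F)F
Why: Silyl ether formation with the silyl triflate and a hindered base protects the C6 hydroxyl through the hydride, palladium and Mitsunobu steps and blocks enolisation toward C6.

Step 13
Reactants: 19 2,2,6-trimethyl-4H-1,3-dioxin-4-one; 20 2-(trimethylsilyl)ethanol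
Product: 21 2-(trimethylsilyl)ethyl 3-oxobutanoate
Conditions: toluene, 110 °C
Reagents that add atoms: none
Why: Thermal cycloreversion of the dioxinone to acetylketene (loss of acetone) and addition of the alcohol give the acetoacetate (acetoacetylation).

Step 14
Reactants: 21 β-keto ester
Product: 22 2-(trimethylsilyl)ethyl (2E)-3-(trifluoromethylsulfonyloxy)but-2-enoate
Conditions: Tf2O, 25% aq. Me4NOH, toluene, 5 °C
Reagents that add atoms: trifluoromethanesulfonic anhydride, O=S(=O)(OS(=O)(=O)C(F)(F)F)C(F)(F)F
Why: O-sulfonylation of the β-keto ester enolate, which with the non-chelating tetramethylammonium counter-ion reacts in its extended form and gives the E enol triflate (triflate trans to the ester) that fixes the later 13E geometry.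

Step 15
Reactants: 18 vinyl ketone; 22 E-enol triflate
Product: 24 2-(trimethylsilyl)ethyl (13E)-6α-(tert-butyldimethylsilyloxy)-7-oxolabd-13-en-15-oate (8βH/9βH), via alkylborane 23 (not isolated)
Conditions: 9-BBN, THF, 0 °C to rt; then 22, PdCl2(dppf) (cat.), AsPh3, 3 M aq. K3PO4, DMF, rt
Reagents that add atoms: none
Why: Anti-Markovnikov hydroboration of the monosubstituted alkene by 9-BBN (faster than reduction of the doubly α-branched ketone) and B-alkyl Suzuki–Miyaura coupling with the enol triflate form C12–C13 with retention of alkene geometry, so the chain ends trans to the ester.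

Step 16
Reactants: 24 saturated keto ester
Product: 26 2-(trimethylsilyl)ethyl (13E)-6α-(tert-butyldimethylsilyloxy)-7-oxolabda-8,13-dien-15-oate, via silyl enol ether 25 (not isolated)
Conditions: Me3SiOTf, Et3N, CH2Cl2, 0 °C; then Pd(OAc)2, MeCN, 40 °C
Reagents that add atoms: none
Why: Soft enolisation goes toward C8 because the only C6 hydrogen is axial beneath the C4β and C10 methyls on a silyloxy carbon, and Saegusa–Ito oxidation (palladation at C8, β-hydride elimination of H9) gives the conjugated tetrasubstituted C8=C9 enone and removes the C8 and C9 stereocentres.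

Step 17
Reactants: 26 enone
Product: 27 2-(trimethylsilyl)ethyl (13E)-6α-(tert-butyldimethylsilyloxy)-7β-hydroxylabda-8,13-dien-15-oate
Conditions: NaBH4, CeCl3·7H2O, MeOH, −40 °C
Reagents that add atoms: none
Why: Luche 1,2-reduction in which hydride adds along the axial trajectory on the α face, anti to the C10 methyl, to give the pseudo-equatorial 7β-alcohol, while the β,β-disubstituted enoate is not reduced.

Step 18
Reactants: 27 7β-allylic alcohol
Product: 28 2-(trimethylsilyl)ethyl (13E)-6α-(tert-butyldimethylsilyloxy)-7α-(3-methylbutanoyloxy)labda-8,13-dien-15-oate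
Conditions: 3-methylbutanoic acid, PPh3, DIAD, toluene, 0 °C to rt
Reagents that add atoms: 3-methylbutanoic acid, CC(C)CC(O)=O
Why: Mitsunobu esterification, in which SN2 attack of isovalerate on the C7 oxyphosphonium ion inverts the centre and installs the 7α-ester directly, as in 3β-to-3α inversions of steroidal allylic alcohols, with SN2′ attack at the fully substituted C9 blocked.

Step 19
Reactants: 28 silyl ether diester
Product: 29 2-(trimethylsilyl)ethyl (13E)-6α-hydroxy-7α-(3-methylbutanoyloxy)labda-8,13-dien-15-oate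
Conditions: HF·pyridine, pyridine, THF, 0 °C to rt
Reagents that add atoms: none
Why: Cleavage of the silyl ether by buffered hydrogen fluoride; the 2-(trimethylsilyl)ethyl ester needs free fluoride ion and survives, and the weakly acidic medium does not promote migration of the C7 acyl group to the cis C6 hydroxyl.

Step 20
Reactants: 29 6α-alcohol
Product: 30 2-(trimethylsilyl)ethyl (13E)-7α-(3-methylbutanoyloxy)-6-oxolabda-8,13-dien-15-oate
Conditions: Dess–Martin periodinane, CH2Cl2, 0 °C to rt
Reagents that add atoms: none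
Why: Dess–Martin oxidation gives the C6 ketone without base, so C7–H (α to the ketone and allylic) and the trans-fused C5–H are not epimerised.

Step 21
Reactants: 30 C6 ketone
Product: 31 2-(trimethylsilyl)ethyl (13E)-6β-hydroxy-7α-(3-methylbutanoyloxy)labda-8,13-dien-15-oate
Conditions: NaBH4, CeCl3·7H2O, MeOH, −78 °C
Reagents that add atoms: none
Why: Borohydride reduction under Luche conditions, in which the β face of C6 is closed by the syn-axial C4β and C10 methyls, so hydride adds from the α face and gives the axial 6β-alcohol, trans-diaxial to the C7 ester and therefore not prone to acyl migration.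

Step 22
Reactants: 31 6β-alcohol
Product: 32 2-(trimethylsilyl)ethyl (13E)-6β-acetoxy-7α-(3-methylbutanoyloxy)labda-8,13-dien-15-oate
Conditions: Ac2O, Et3N, DMAP (cat.), CH2Cl2, 40 °C
Reagents that add atoms: acetic anhydride, CC(=O)OC(C)=O
Why: DMAP-catalysed acetylation (acyl transfer through the N-acetylpyridinium ion) of the hindered axial 6β-hydroxyl, acetyl being the smallest acyl group to place there.

Step 23
Reactants: 32 silylethyl ester
Product: 33 (13E)-6β-acetoxy-7α-(3-methylbutanoyloxy)labda-8,13-dien-15-oic acid (CNP0328312.2)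
Conditions: Bu4NF, THF, 0 °C to rt; then cold 0.5 M HCl
Reagents that add atoms: none
Why: Fluoride attacks silicon and the 2-(trimethylsilyl)ethyl ester fragments with loss of ethene and Me3SiF, which frees the C15 acid without hydrolysing the hindered acetate or the isovalerate.

**Compound list**

1 | 7-methoxy-3,4-dihydronaphthalen-1(2H)-one | COc1ccc2CCCC(=O)c2c1 | starting material
2 | 7-methoxy-1,1-dimethyl-1,2,3,4-tetrahydronaphthalene | COc1ccc2CCCC(C)(C)c2c1 | intermediate
3 | 7-methoxy-1,1-dimethyl-1,2,3,4,5,8-hexahydronaphthalene (Birch enol ether) | COC1=CCC2=C(C1)C(C)(C)CCC2 | intermediate (not isolated)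
4 | 8,8-dimethyl-3,4,5,6,7,8-hexahydronaphthalen-2(1H)-one (C7 ketone, C5=C10 alkene) | O=C1CCC2=C(C1)C(C)(C)CCC2 | intermediate
5 | (2R)-8,8-dimethyl-1,2,3,4,5,6,7,8-octahydronaphthalen-2-ol (7β-hydroxy-4,4-dimethyl-5(10)-octalin) | O[C@@H]1CCC2=C(C1)C(C)(C)CCC2 | intermediate
6 | (2R,4aR,8aR)-8,8-dimethyl-1,2,3,4,5,6,7,8-octahydro-4a,8a-methanonaphthalen-2-ol (5β,10β-methano-7β-ol) | O[C@@H]1CC[C@]23C[C@@]2(C1)C(C)(C)CCC3 | intermediate
7 | (4aR,8aR)-8,8-dimethyl-3,4,5,6,7,8-hexahydro-4a,8a-methanonaphthalen-2(1H)-one | O=C1CC[C@]23C[C@@]2(C1)C(C)(C)CCC3 | intermediate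
8 | (4aR)-4a,8,8-trimethyl-4,4a,5,6,7,8-hexahydronaphthalen-2(3H)-one (10β-methyl C5=C6 enone) | O=C1CC[C@@]2(C)CCCC(C)(C)C2=C1 | intermediate
9 | lithium dienolate of 8 (C7–OLi, C7=C8, C5=C6) | [Li]OC1=CC[C@@]2(C)CCCC(C)(C)C2=C1 | intermediate (not isolated)
10 | (3S,4aR)-3,4a,8,8-tetramethyl-4,4a,5,6,7,8-hexahydronaphthalen-2(3H)-one (8α-methyl enone) | O=C1[C@@H](C)C[C@@]2(C)CCCC(C)(C)C2=C1 | intermediate
11 | (4aR)-3,4a,8,8-tetramethyl-5,6,7,8-tetrahydronaphthalen-2(4aH)-one (cross-conjugated dienone) | O=C1C(C)=C[C@@]2(C)CCCC(C)(C)C2=C1 | intermediate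
12 | 7-(trimethylsilyloxy)-13,14,15,16-tetranorlabda-5,7,11-triene (9α-vinyl, 9β-H) | C[Si](C)(C)OC1=C(C)[C@@H](C=C)[C@@]2(C)CCCC(C)(C)C2=C1 | intermediate (not isolated)
13 | 13,14,15,16-tetranorlabda-5,11-dien-7-one (8α-methyl, 9α-vinyl; 8β-H, 9β-H) | O=C1[C@@H](C)[C@@H](C=C)[C@@]2(C)CCCC(C)(C)C2=C1 | intermediate
14 | lithium 13,14,15,16-tetranorlabda-6,11-dien-7-olate (5α-H, 8β-H, 9β-H) | C1=C(O[Li])[C@@H](C)[C@@H](C=C)[C@@]2(C)CCCC(C)(C)[C@H]12 | intermediate (not isolated)
15 | 7-(trimethylsilyloxy)-13,14,15,16-tetranorlabda-6,11-diene (5α-H, 8β-H, 9β-H) | C1=C(O[Si](C)(C)C)[C@@H](C)[C@@H](C=C)[C@@]2(C)CCCC(C)(C)[C@H]12 | intermediate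
16 | 6α,7α-epoxy-7β-(trimethylsilyloxy)-13,14,15,16-tetranorlabd-11-ene (5α-H, 8β-H, 9β-H) | [C@@H]12O[C@@]2(O[Si](C)(C)C)[C@@H](C)[C@@H](C=C)[C@@]3(C)CCCC(C)(C)[C@H]13 | intermediate (not isolated)
17 | 6α-hydroxy-13,14,15,16-tetranorlabd-11-en-7-one (5α-H, 8β-H, 9β-H) | O[C@H]1C(=O)[C@@H](C)[C@@H](C=C)[C@@]2(C)CCCC(C)(C)[C@H]12 | intermediate
18 | 6α-(tert-butyldimethylsilyloxy)-13,14,15,16-tetranorlabd-11-en-7-one (5α-H, 8β-H, 9β-H) | CC(C)(C)[Si](C)(C)O[C@H]1C(=O)[C@@H](C)[C@@H](C=C)[C@@]2(C)CCCC(C)(C)[C@H]12 | intermediate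
19 | 2,2,6-trimethyl-4H-1,3-dioxin-4-one | CC1=CC(=O)OC(C)(C)O1 | starting material
20 | 2-(trimethylsilyl)ethanol | C[Si](C)(C)CCO | starting material
21 | 2-(trimethylsilyl)ethyl 3-oxobutanoate | CC(=O)CC(=O)OCC[Si](C)(C)C | intermediate
22 | 2-(trimethylsilyl)ethyl (2E)-3-(trifluoromethylsulfonyloxy)but-2-enoate | C/C(OS(=O)(=O)C(F)(F)F)=C\C(=O)OCC[Si](C)(C)C | intermediate
23 | 12-(9-borabicyclo[3.3.1]nonan-9-yl)-6α-(tert-butyldimethylsilyloxy)-13,14,15,16-tetranorlabdan-7-one (5α-H, 8β-H, 9β-H) | CC(C)(C)[Si](C)(C)O[C@H]1C(=O)[C@@H](C)[C@@H](CCB3C4CCCC3CCC4)[C@@]2(C)CCCC(C)(C)[C@H]12 | intermediate (not isolated)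
24 | 2-(trimethylsilyl)ethyl (13E)-6α-(tert-butyldimethylsilyloxy)-7-oxolabd-13-en-15-oate (5α-H, 8β-H, 9β-H) | CC(C)(C)[Si](C)(C)O[C@H]1C(=O)[C@@H](C)[C@@H](CC/C(C)=C/C(=O)OCC[Si](C)(C)C)[C@@]2(C)CCCC(C)(C)[C@H]12 | intermediate
25 | 2-(trimethylsilyl)ethyl (13E)-6α-(tert-butyldimethylsilyloxy)-7-(trimethylsilyloxy)labda-7,13-dien-15-oate (5α-H, 9β-H) | CC(C)(C)[Si](C)(C)O[C@H]1C(O[Si](C)(C)C)=C(C)[C@@H](CC/C(C)=C/C(=O)OCC[Si](C)(C)C)[C@@]2(C)CCCC(C)(C)[C@H]12 | intermediate (not isolated)
26 | 2-(trimethylsilyl)ethyl (13E)-6α-(tert-butyldimethylsilyloxy)-7-oxolabda-8,13-dien-15-oate | CC(C)(C)[Si](C)(C)O[C@H]1C(=O)C(C)=C(CC/C(C)=C/C(=O)OCC[Si](C)(C)C)[C@@]2(C)CCCC(C)(C)[C@H]12 | intermediate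
27 | 2-(trimethylsilyl)ethyl (13E)-6α-(tert-butyldimethylsilyloxy)-7β-hydroxylabda-8,13-dien-15-oate | CC(C)(C)[Si](C)(C)O[C@H]1[C@H](O)C(C)=C(CC/C(C)=C/C(=O)OCC[Si](C)(C)C)[C@@]2(C)CCCC(C)(C)[C@H]12 | intermediate
28 | 2-(trimethylsilyl)ethyl (13E)-6α-(tert-butyldimethylsilyloxy)-7α-(3-methylbutanoyloxy)labda-8,13-dien-15-oate | CC(C)(C)[Si](C)(C)O[C@H]1[C@@H](OC(=O)CC(C)C)C(C)=C(CC/C(C)=C/C(=O)OCC[Si](C)(C)C)[C@@]2(C)CCCC(C)(C)[C@H]12 | intermediate
29 | 2-(trimethylsilyl)ethyl (13E)-6α-hydroxy-7α-(3-methylbutanoyloxy)labda-8,13-dien-15-oate | O[C@H]1[C@@H](OC(=O)CC(C)C)C(C)=C(CC/C(C)=C/C(=O)OCC[Si](C)(C)C)[C@@]2(C)CCCC(C)(C)[C@H]12 | intermediate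
30 | 2-(trimethylsilyl)ethyl (13E)-7α-(3-methylbutanoyloxy)-6-oxolabda-8,13-dien-15-oate | O=C1[C@@H](OC(=O)CC(C)C)C(C)=C(CC/C(C)=C/C(=O)OCC[Si](C)(C)C)[C@@]2(C)CCCC(C)(C)[C@H]12 | intermediate
31 | 2-(trimethylsilyl)ethyl (13E)-6β-hydroxy-7α-(3-methylbutanoyloxy)labda-8,13-dien-15-oate | O[C@@H]1[C@@H](OC(=O)CC(C)C)C(C)=C(CC/C(C)=C/C(=O)OCC[Si](C)(C)C)[C@@]2(C)CCCC(C)(C)[C@H]12 | intermediate
32 | 2-(trimethylsilyl)ethyl (13E)-6β-acetoxy-7α-(3-methylbutanoyloxy)labda-8,13-dien-15-oate | CC(=O)O[C@@H]1[C@@H](OC(=O)CC(C)C)C(C)=C(CC/C(C)=C/C(=O)OCC[Si](C)(C)C)[C@@]2(C)CCCC(C)(C)[C@H]12 | intermediate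
33 | (13E)-6β-acetoxy-7α-(3-methylbutanoyloxy)labda-8,13-dien-15-oic acid (CNP0328312.2) | CC(=O)O[C@@H]1[C@@H](OC(=O)CC(C)C)C(C)=C(CC/C(C)=C/C(=O)O)[C@@]2(C)CCCC(C)(C)[C@H]12 | target

**Step count and risks**

Total step count: 23. Longest linear sequence: 21 steps (steps 1–12 and 15–23); steps 13 and 14 are a two-step branch to triflate 22.

Steps most likely to fail:

Step 16. Palladation of the crowded, fully substituted enol ether may be slow, and β-hydride elimination may run toward the C17 methyl instead of H9, giving the exocyclic alkene or returning ketone 24. The fallback replaces palladium-mediated dehydrogenation by halogenation and dehydrohalogenation. It sets out from 25, made from 24 as in step 16. N-Bromosuccinimide in THF at 0 °C should convert 25 into the 8-bromo-8-methyl ketone F4. Heating F4 with Li2CO3 and LiBr in DMF at 120 °C should remove HBr under equilibrating conditions that funnel exocyclic or deconjugated isomers into the conjugated tetrasubstituted enone. The route is rejoined at 26.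

Step 18. Ionisation of the allylic oxyphosphonium ion, which is flanked by the silyloxy-bearing C6 and the methyl-bearing alkene carbon, may outrun SN2 attack and lead to elimination or to partial retention at C7. The fallback replaces inversion by a reagent-controlled reduction. It sets out from enone 26. LiBH(s-Bu)3 in THF at −78 °C should deliver hydride along the equatorial trajectory from the β face and give the 7α-alcohol F5. Acylation of F5 with 3-methylbutanoic anhydride, Et3N and DMAP rejoins the route at 28.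

Step 3. The enzyme may discriminate poorly between the two methylene flanks of the ketone, or may favour the S carbinol, so that enantiomeric purity is lost at the only point where absolute configuration enters the route. The fallback replaces asymmetric reduction by classical resolution. It sets out from 4. NaBH4 in MeOH should give the racemic alcohol F1. Esterification with (S)-O-acetylmandelic acid (DCC, DMAP) should give two diastereomers, the (2R)-carbinol ester F2 and the (2S)-carbinol ester F3, which are separated by chromatography or crystallisation. Excess LiOH in aqueous THF cleaves F2, and the route is rejoined at 5.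

Further compounds
F1 | step 3 | racemic 8,8-dimethyl-1,2,3,4,5,6,7,8-octahydronaphthalen-2-ol | OC1CCC2=C(C1)C(C)(C)CCC2
F2 | step 3 | (2R)-8,8-dimethyl-1,2,3,4,5,6,7,8-octahydronaphthalen-2-yl (2S)-2-acetoxy-2-phenylacetate | CC(=O)O[C@@H](c1ccccc1)C(=O)O[C@@H]1CCC2=C(C1)C(C)(C)CCC2
F3 | step 3 | (2S)-8,8-dimethyl-1,2,3,4,5,6,7,8-octahydronaphthalen-2-yl (2S)-2-acetoxy-2-phenylacetate | CC(=O)O[C@@H](c1ccccc1)C(=O)O[C@H]1CCC2=C(C1)C(C)(C)CCC2
F4 | step 16 | 2-(trimethylsilyl)ethyl (13E)-8-bromo-6α-(tert-butyldimethylsilyloxy)-7-oxolabd-13-en-15-oate (C8 epimers, 9β-H) | CC(C)(C)[Si](C)(C)O[C@H]1C(=O)C(C)(Br)[C@@H](CC/C(C)=C/C(=O)OCC[Si](C)(C)C)[C@@]2(C)CCCC(C)(C)[C@H]12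
F5 | step 18 | 2-(trimethylsilyl)ethyl (13E)-6α-(tert-butyldimethylsilyloxy)-7α-hydroxylabda-8,13-dien-15-oate | CC(C)(C)[Si](C)(C)O[C@H]1[C@@H](O)C(C)=C(CC/C(C)=C/C(=O)OCC[Si](C)(C)C)[C@@]2(C)CCCC(C)(C)[C@H]12
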